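The C2–C3 oxirane is cut back to a ring enone, with its oxygen lent by a hydroperoxide on C8 of the C5 side chain (carvone numbering; side chain C7–C14). The key step exploits the cis relation between the C2–C3 oxirane of the cyclohexanone ring and the C5 substituent, whose C8 is oxygenated: the four atoms C7–C8–O–O reach from C5 to C3 on that face only. In one operation the base-triggered transfer sets C2 and C3, closes the oxirane and frees the C8 allylic alcohol that then directs the C7 spiro-epoxidation. The precursor is trans-6-isovaleryloxycarvone, from (R)-carvone, carrying a primary allylic hydroperoxide on its former isopropenyl group.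

Key step: step 5

Remark on locants: C1 ring ketone, C2 methyl-bearing carbon, C3, C4, C5 side-chain-bearing carbon, C6 ester-bearing carbon, C7 spiro-oxirane carbon with C14 its CH2, C8 side-chain ketone, C9=C10 alkene, C11 carbinol carbon.
Remark on numbering: reagents, catalysts and solvents carry no compound number.

Step 1
Reactants: 1 (R)-(−)-carvone
Product: 3 kinetic C6 trimethylsilyl dienol ether of carvone, via lithium dienolate 2 (not isolated)
Conditions: LiN(iPr)2, THF, −78 °C; Me3SiCl, −78 → 0 °C; non-aqueous work-up (pentane, filtration)
Reagents that add atoms: chlorotrimethylsilane, C[Si](C)(C)Cl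
Why: Kinetic α′-deprotonation of the cross-conjugated enone at C6 by the hindered amide, followed by O-silylation of the dienolate (silyl enol ether formation), gives the 2-silyloxy diene and leaves C5 untouched.

Step 2
Reactants: 3 kinetic C6 trimethylsilyl dienol ether of carvone
Product: 6 trans-6-hydroxycarvone, via silyloxy oxirane 4 (not isolated), via 6-trimethylsilyloxycarvone 5 (not isolated)
Conditions: mCPBA (1.0 equiv), hexane–CH2Cl2, −15 °C; then 1 M HCl, THF, 0 °C
Reagents that add atoms: 3-chloroperoxybenzoic acid, OOC(=O)c1cccc(Cl)c1
Why: Rubottom oxidation, in which the peracid epoxidises the electron-rich enol ether bond on the face anti to the C5 isopropenyl group, silyl migration opens the oxirane to the α-silyloxy ketone and dilute acid frees the C6 hydroxyl, which is thereby set trans to C5.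

Step 3
Reactants: 6 trans-6-hydroxycarvone; 7 isovaleryl chloride
Product: 8 trans-6-isovaleryloxycarvone
Conditions: pyridine, DMAP (cat.), CH2Cl2, 0 °C
Reagents that add atoms: none
Why: DMAP-catalysed O-acylation of the secondary α-ketol forms no stereocentre, and the trans (diequatorial) arrangement at C5 and C6 is also the thermodynamic one, so enolisation cannot erode it.

Step 4
Reactants: 8 trans-6-isovaleryloxycarvone
Product: 9 side-chain allylic hydroperoxide
Conditions: O2, tetraphenylporphyrin (cat.), CH2Cl2, 0 °C, visible light (> 500 nm)
Reagents that add atoms: dioxygen, O=O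
Why: Schenck ene reaction, in which singlet oxygen attacks only the electron-rich 1,1-disubstituted alkene (the enone is electron-poor and not excited at this wavelength), bonds to the terminal CH2 and abstracts a methyl hydrogen rather than the poorly aligned C5–H, which should give the primary 2-substituted allyl hydroperoxide with no stereocentre touched.

Step 5
Reactants: 9 side-chain allylic hydroperoxide
Product: 11 cis-2,3-epoxy ketone with 3-hydroxyprop-1-en-2-yl side chain, via dioxepane enolate 10 (not isolated)
Conditions: DBU (0.2 equiv), toluene, 0.005 M (slow addition of 9), 0 °C → rt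
Reagents that add atoms: none
Why: Proposed new method: DBU deprotonates the hydroperoxide, the tethered peroxide anion adds in a conjugate (peroxy-Michael) sense to C3 of the ring enone to give the dioxepane enolate 10, and the enolate carbon C2 then attacks the C3-bound oxygen and expels the C8 alkoxide with O–O cleavage, which is an intramolecular Weitz–Scheffer epoxidation that turns over because the alkoxide deprotonates the next hydroperoxide. The closest known reactions are the epoxidation of cyclohexenones by tert-butyl hydroperoxide and DBU between two molecules and peroxy-Michael cyclisations that give 1,2-dioxacycles. The transient seven-membered 1,2-dioxepane (C3, C4, C5, C7, C8 and the two oxygens) closes 7-exo-trig and the oxirane closes 3-exo-tet at oxygen, and since C2 lies outside the dioxepane the O–O bond can stand anti to it as that displacement requires. C3 is set by the C5 stereocentre, because the four-atom tether can bridge C5 and C3 only when both bonds are axial on the same face of the half-chair, and C2 is set by C3, because the oxirane can only close on the face that already carries the C3 oxygen. The step needs attack cis to the side chain, opposite to the anti preference of external peroxide anions, and needs the peroxide to act as a nucleophile before it dehydrates (Kornblum–DeLaMare) or attacks the ester; the tether, the high dilution, the lack of any other electrophilic alkene (the tether cannot reach its own C7=C14 bond) and the non-nucleophilic amidine base are what secure this.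

Step 6
Reactants: 11 cis-2,3-epoxy ketone with 3-hydroxyprop-1-en-2-yl side chain
Product: 12 bis-epoxy primary alcohol
Conditions: Ti(OiPr)4 (0.3 equiv), L-(+)-diethyl tartrate (0.36 equiv), tBuOOH (anhydrous, in isooctane), 4 Å molecular sieves, CH2Cl2, −20 °C; aqueous citric acid work-up
Reagents that add atoms: tert-butyl hydroperoxide, CC(C)(C)OO
Why: Katsuki–Sharpless asymmetric epoxidation, in which the primary allylic alcohol binds the catalyst formed from Ti(OiPr)4 and the tartrate, and L-(+)-tartrate, which gives (S)-2-substituted glycidols from 2-substituted allyl alcohols, should add oxygen to the C7=C14 face that makes C7 S under reagent control over the neighbouring C5 centre, with ketone, ring oxirane and ester as spectators.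

Step 7
Reactants: 12 bis-epoxy primary alcohol
Product: 13 bis-epoxy aldehyde
Conditions: Dess–Martin periodinane, pyridine, CH2Cl2, 0 °C → rt
Reagents that add atoms: none
Why: Dess–Martin oxidation under pyridine buffering turns the primary alcohol into an aldehyde that has no α-hydrogen, so C7 keeps its geometry (its descriptor becomes R only through a change of priorities) and the oxiranes and ester are not exposed to acid or strong base.

Step 8
Reactants: 14 2-methylbut-3-yn-2-ol
Product: 15 triethylsilyl ether of 2-methylbut-3-yn-2-ol
Conditions: Et3SiOSO2CF3, 2,6-lutidine, CH2Cl2, 0 °C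
Reagents that add atoms: triethylsilyl trifluoromethanesulfonate, CC[Si](CC)(CC)OS(=O)(=O)C(F)(F)F
Why: O-Silylation with the reactive silyl triflate covers the hindered tertiary alcohol, so that no acidic hydroxyl consumes the zirconium hydride or the organozinc reagent in the next step.

Step 9
Reactants: 15 triethylsilyl ether of 2-methylbut-3-yn-2-ol; 13 bis-epoxy aldehyde
Product: 18 C8 carbinol adduct (both C8 epimers), via alkenylzirconocene chloride 16 (not isolated), via alkenylmethylzinc 17 (not isolated)
Conditions: 15, Cp2Zr(H)Cl, CH2Cl2, rt; Me2Zn, toluene, −65 °C; 13, −65 → 0 °C; aqueous NH4Cl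
Reagents that add atoms: none
Why: Syn hydrozirconation of the terminal alkyne puts zirconium on the terminal carbon and fixes the E geometry, and zirconium-to-zinc transmetalation gives an alkenylzinc whose 1,2-addition to the aldehyde should be far faster than attack on the hindered C1 ketone, the ester or the oxiranes; the C8 carbinol forms as both epimers, which is harmless because C8 is oxidised next.

Step 10
Reactants: 18 C8 carbinol adduct (both C8 epimers)
Product: 19 triethylsilyl ether of the target
Conditions: Dess–Martin periodinane, pyridine, CH2Cl2, 0 °C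
Reagents that add atoms: none
Why: Dess–Martin oxidation of the allylic C8 carbinol should converge both epimers on the single E-enone under buffered conditions that leave the oxiranes, the ester and the silyl ether alone.

Step 11
Reactants: 19 triethylsilyl ether of the target
Product: 20 CNP0292003.1
Conditions: HF·pyridine, pyridine, THF, 0 °C
Reagents that add atoms: none
Why: Fluoride-mediated desilylation under pyridine buffering should remove the tertiary triethylsilyl ether while the two oxiranes (both α to a ketone and so deactivated toward acid opening), the enone and the ester persist.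

Compound list
1 | (R)-(−)-carvone, (5R)-2-methyl-5-(prop-1-en-2-yl)cyclohex-2-en-1-one | CC1=CC[C@H](CC1=O)C(C)=C | starting material
2 | lithium dienolate of carvone (C1–OLi, C1=C6 and C2=C3 double bonds, C5 unchanged) | CC1=CC[C@H](C=C1O[Li])C(C)=C | intermediate (not isolated)
3 | kinetic C6 trimethylsilyl dienol ether of carvone (C1–OSiMe3, C1=C6 and C2=C3 double bonds) | CC1=CC[C@H](C=C1O[Si](C)(C)C)C(C)=C | intermediate
4 | silyloxy oxirane: C1–C6 epoxide of 3, oxirane oxygen trans to the C5 isopropenyl group | O1[C@@H]2[C@@]1(O[Si](C)(C)C)C(C)=CC[C@H]2C(C)=C | intermediate (not isolated)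
5 | trans-6-(trimethylsilyloxy)carvone | C[Si](C)(C)O[C@@H]1C(=O)C(C)=CC[C@H]1C(C)=C | intermediate (not isolated)
6 | trans-6-hydroxycarvone, (5S,6S)-6-hydroxy-2-methyl-5-(prop-1-en-2-yl)cyclohex-2-en-1-one | O[C@@H]1C(=O)C(C)=CC[C@H]1C(C)=C | intermediate
7 | isovaleryl chloride (3-methylbutanoyl chloride) | CC(C)CC(=O)Cl | starting material
8 | trans-6-isovaleryloxycarvone (3-methylbutanoate of 6) | CC(C)CC(=O)O[C@@H]1C(=O)C(C)=CC[C@H]1C(C)=C | intermediate
9 | side-chain allylic hydroperoxide: 8 with the C5 substituent changed to 3-hydroperoxyprop-1-en-2-yl | CC(C)CC(=O)O[C@@H]1C(=O)C(C)=CC[C@H]1C(=C)COO | intermediate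
10 | dioxepane enolate: C1(O−)=C2 enolate in which C3 and C5 are bridged on one face by O–O–CH2–C(=CH2), drawn as the anion (counter-ion protonated DBU) | CC(C)CC(=O)O[C@@H]1C([O-])=C(C)[C@@H]2C[C@H]1C(=C)COO2 | intermediate (not isolated)
11 | cis-2,3-epoxy ketone: C2–C3 oxirane on the face of the C5 substituent, C5 substituent 3-hydroxyprop-1-en-2-yl, C6 ester trans to C5 | CC(C)CC(=O)O[C@@H]1C(=O)[C@@]2(C)O[C@H]2C[C@H]1C(=C)CO | intermediate
12 | bis-epoxy primary alcohol: 11 with the side chain turned into (2S)-2-(hydroxymethyl)oxiran-2-yl | CC(C)CC(=O)O[C@@H]1C(=O)[C@@]2(C)O[C@H]2C[C@H]1[C@]1(CO)CO1 | intermediate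
13 | bis-epoxy aldehyde: side chain (2R)-2-formyloxiran-2-yl | CC(C)CC(=O)O[C@@H]1C(=O)[C@@]2(C)O[C@H]2C[C@H]1[C@]1(C=O)CO1 | intermediate
14 | 2-methylbut-3-yn-2-ol | CC(C)(O)C#C | starting material
15 | triethyl[(2-methylbut-3-yn-2-yl)oxy]silane | CC[Si](CC)(CC)OC(C)(C)C#C | intermediate
16 | (E)-alkenylzirconocene chloride Cp2Zr(Cl)CH=CH–C(CH3)2OSiEt3 (cyclopentadienyl ligands drawn σ-bonded) | CC[Si](CC)(CC)OC(C)(C)/C=C/[Zr](Cl)(C1C=CC=C1)C1C=CC=C1 | intermediate (not isolated)
17 | (E)-alkenyl(methyl)zinc CH3Zn–CH=CH–C(CH3)2OSiEt3 | CC[Si](CC)(CC)OC(C)(C)/C=C/[Zn]C | intermediate (not isolated)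
18 | C8 carbinol adduct, both C8 epimers: side chain (2R)-2-[(E)-1-hydroxy-4-methyl-4-(triethylsilyloxy)pent-2-enyl]oxiran-2-yl | CC(C)CC(=O)O[C@@H]1C(=O)[C@@]2(C)O[C@H]2C[C@H]1[C@]1(C(O)/C=C/C(C)(C)O[Si](CC)(CC)CC)CO1 | intermediate
19 | triethylsilyl ether of the target (C8 ketone, E-enone, C11–OSiEt3) | CC(C)CC(=O)O[C@@H]1C(=O)[C@@]2(C)O[C@H]2C[C@H]1[C@]1(C(=O)/C=C/C(C)(C)O[Si](CC)(CC)CC)CO1 | intermediate
20 | CNP0292003.1, (1S,3S,4R,6S)-4-{(2R)-2-[(2E)-4-hydroxy-4-methylpent-2-enoyl]oxiran-2-yl}-1-methyl-2-oxo-7-oxabicyclo[4.1.0]heptan-3-yl 3-methylbutanoate | CC(C)CC(=O)O[C@@H]1C(=O)[C@@]2(C)O[C@H]2C[C@H]1[C@]1(C(=O)/C=C/C(C)(C)O)CO1 | target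

Total step count: 11.
Longest linear sequence: 10 steps (steps 1 to 7 and 9 to 11, from carvone); step 8 lies on the side branch.

Steps most likely to fail

1. Step 5.
- **Risk:** The tethered conjugate addition may be slower than base-induced dehydration of the hydroperoxide, or slower than oxygen transfer between two molecules on the wrong face.
- **Fallback (known reactions only, from 8 back to 11):** Luche reduction of 8 (NaBH4, CeCl3·7H2O, MeOH, −78 °C) should give, by axial hydride delivery, the cis C1 allylic alcohol F1, whose hydroxyl is cis to the C5 group. Hydroxyl-directed epoxidation (VO(acac)2, tBuOOH, CH2Cl2) should then give the syn epoxy alcohol F2, with the oxirane cis to C5 and the isopropenyl group untouched. Dess–Martin oxidation gives the cis-epoxy ketone F3. The Schenck ene reaction under the conditions of step 4 gives the side-chain hydroperoxide F4, and PPh3 reduces it to 11.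

2. Step 4.
- **Risk:** The 1,1-disubstituted alkene may take up singlet oxygen too slowly, so that long irradiation degrades the hydroperoxide, or hydrogen may be abstracted from C5 instead of from the methyl group.
- **Fallback (from 8 back to 9):** Ene-type allylic chlorination with hypochlorous acid, made from Ca(OCl)2 and CO2 in CH2Cl2–water, should give the allylic chloride F5. Finkelstein exchange (NaI, acetone) gives the allylic iodide F6. Silver-assisted substitution with anhydrous H2O2 (AgOSO2CF3, Et2O, 0 °C, dark) then gives 9 without base. The 2-substituted allyl unit is symmetrical, so allylic transposition changes nothing.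

3. Step 9.
- **Risk:** Chemoselectivity may be lost, with the alkenylzinc adding to the electron-poor C1 ketone or the Lewis acidic Cp2Zr(CH3)Cl and zinc alkoxides opening an oxirane.
- **Fallback (from 15, rejoining at 18):** Hydrozirconation of 15 with Cp2Zr(H)Cl followed by iodine gives the (E)-alkenyl iodide F7. Nozaki–Hiyama–Kishi coupling of F7 with 13 (CrCl2, catalytic NiCl2, DMSO, rt) gives 18, since alkenyl species of trivalent chromium add to aldehydes much faster than to ketones or esters.

Further compounds
F1 | step 5 | cis C1 allylic alcohol from Luche reduction of 8 (C1–OH cis to the C5 isopropenyl group, trans to the C6 ester) | CC(C)CC(=O)O[C@@H]1[C@@H](O)C(C)=CC[C@H]1C(C)=C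
F2 | step 5 | syn epoxy alcohol (C2–C3 oxirane on the face of the C1 hydroxyl and of the C5 group) | CC(C)CC(=O)O[C@@H]1[C@@H](O)[C@@]2(C)O[C@H]2C[C@H]1C(C)=C
F3 | step 5 | cis-epoxy ketone bearing the intact isopropenyl group | CC(C)CC(=O)O[C@@H]1C(=O)[C@@]2(C)O[C@H]2C[C@H]1C(C)=C
F4 | step 5 | side-chain hydroperoxide of the cis-epoxy ketone (C5 substituent 3-hydroperoxyprop-1-en-2-yl) | CC(C)CC(=O)O[C@@H]1C(=O)[C@@]2(C)O[C@H]2C[C@H]1C(=C)COO
F5 | step 4 | allylic chloride (8 with the C5 substituent changed to 3-chloroprop-1-en-2-yl) | CC(C)CC(=O)O[C@@H]1C(=O)C(C)=CC[C@H]1C(=C)CCl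
F6 | step 4 | allylic iodide (C5 substituent 3-iodoprop-1-en-2-yl) | CC(C)CC(=O)O[C@@H]1C(=O)C(C)=CC[C@H]1C(=C)CI
F7 | step 9 | (E)-alkenyl iodide, triethyl{[(3E)-4-iodo-2-methylbut-3-en-2-yl]oxy}silane | CC[Si](CC)(CC)OC(C)(C)/C=C/I
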